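## Structural features

The target is two six-membered carbocycles joined through one methylene carbon. Ring A is the benzene ring of a 2,2-dimethyl-2H-chromene with hexanoyl at C8, hydroxyl at C5 and C7 and the bridge at C6. Ring B is an enolised 2-acetylcyclohexane-1,3,5-trione, numbered here B1 (bridge carbon), B2, B3 (quaternary), B4, B5 (acetyl-bearing), B6.

The only stereocentre is B3, which carries methyl and geranyl. It has no stereogenic neighbour and is chiral only because its two carbonyl neighbours differ further out: B4 leads to the acetyl-bearing B5, B2 to the bridge carbon B1. In the tautomer drawn it is R.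

Ring A is fully substituted, and the hexanoyl group sits between the pyran-oxygen carbon C8a and a hydroxyl, not between two hydroxyls. The fragile parts are the chromene double bond and the two trisubstituted alkenes of geranyl (acid, electrophiles, oxidants), the electron-rich phenols (oxidation), the enolised β-triketone (cleavage next to B3 by nucleophilic base, strong metal chelation) and the bridge itself, which can migrate between rings under acid or heat.

The real difficulties are the orientation of hexanoyl relative to the pyran oxygen on ring A, the absolute configuration of a quaternary carbon whose two flanks differ only remotely, and an unsymmetrical methylene coupling of two nucleophiles. The key step uses the fact that C8, C8a and C4a of ring A are contiguous and correspond to the α-carbon, the enol-ether carbon and the γ-carbon of a 2-(acylmethylene)tetrahydropyran, while C7–C6–C5, oxygenated at both ends, is a malonyl unit.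

## Logic of the disconnections

21 ⇒ 9 + 18 and one carbon. Both bonds of the bridging methylene are cut (C6–CH2 and CH2–B1). Each flank is the single unsubstituted, strongly nucleophilic carbon of its ring, so the cut gives two fragments of similar size, leaves the stereocentre inside one of them and needs no protecting group. The forward step must favour the cross-product over the two symmetrical dimers, which is why the one-carbon unit is first fixed on 18 (as 19, then 20) and only then offered to 9.

9 ⇒ 8. The C3=C4 double bond is taken back to the saturated pyran, because the annulation below brings the pyran carbons in at the alkane level. The price is one dehydrogenation that must take hydride from the benzylic carbon without oxidising the two phenols.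

8 ⇒ 5 + 6. Ring A is cut at C8–C7 and C5–C4a. This removes the whole aromatic ring in one move and places hexanoyl, ring oxygen and ring carbon in the right order already in 5, so the usual orientation problem of acylphloroglucinol chemistry does not arise at C8. The demand on the forward step is that the second acylation of 7 occurs on the pyran carbon. It is not free of alternatives: the hexanoyl oxygen and the α-methylene of the pentyl chain can also close six-membered rings, so the step is planned and secured with that in mind. The design of 5 is kept, with one relaxation: it is used as whatever E/Z mixture step 3 gives, since the double bond of 7 rotates easily.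

5 ⇒ 4. The enol-ether bond O1–C8a is cut with formal addition of water. This turns the vinylogous ester into a δ-hydroxy-β-diketone; the forward cyclodehydration has only one ring size open to it.

4 ⇒ 2 + 3. The C8–C8a bond is cut between a ketone α-carbon and a lactone carbonyl. The forward step needs the kinetic methyl enolate of 3 and must stop after one addition.

2 ⇒ 1. One C–CH3 bond and the lactone C–O bond are cut. The forward step needs a methyl nucleophile that prefers the ketone of 1 to its ester.

18 ⇒ 17 ⇒ 15 + 16. Ring B is cut at B4–B5 (attack of a carbon lying between two ketones on the ester) and then at B1–B6 (acetoacetylation of a methyl ketone). The quaternary carbon blocks every other enolisation site, so both forward steps have a single regiochemical course. They must avoid nucleophilic bases, which could cleave next to B3.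

15 ⇒ 12 + 13, and 12 ⇒ 10 + 11. The bond between B3 and the geranyl CH2 is cut. The stereocentre is then set by alkylation of a planar aza-enolate under the control of a removable amino-ester auxiliary; the demand is high facial selectivity and attack at the primary end of the allylic bromide.

## Other disconnections considered

Alternative 1: The cut runs through ring A at C8a–C4a and C5–C6. Four ring carbons (C8a, C8, C7, C6) come from 3-ethoxycyclobut-2-en-1-one A1 and two (C4a, C5) from the prenyl-substituted siloxyalkyne A2. On heating, A1 opens to a vinylketene that adds to A2; opening of the new cyclobutenone and a 6π closure give phenol A3.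

- In its favour: every event of this cascade is established for these reactant classes, the substitution pattern follows from the mechanism, and the three oxygens come out differentiated (free hydroxyl, silyl ether, ethyl ether), with prenyl already on the future C4a. On reliability of the ring-forming step this alternative is the better of the two, because the chosen annulation is untested.
- Against it here: A3 still lacks the hexanoyl group and the bridge, and both must enter at the two remaining ring C–H positions (future C8 and C6). The orientation question that the chosen plan settles inside its precursor therefore returns as a selectivity problem of an electrophilic acylation. The ethyl ether on the future C7 must also be cleaved in a molecule that contains, or will contain, a chromene and a geranyl chain.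
- Comparison: structurally it delivers the pyran carbons as a prenyl group, which is equal in value to the saturated pyran plus dehydrogenation of the chosen plan. In steps, ring A would cost about eight operations (both partners, benzannulation, pyran closure, acylation, two deprotections) against five.

Alternative 2: The cut is in ring B between B1 and B2. The stereocentre is made first: an esterase hydrolyses one of the two enantiotopic ester groups of malonate A4, and the acid is converted into the triacylmethane ester A5. In the dianion of A5 the methyl carbanion of one acetyl group attacks the remaining methyl ester and gives trione A6, which is the same compound as 18.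

- In its favour: the stereocentre comes from a catalytic, auxiliary-free step on a cheap achiral diester, and the closure cannot give a regioisomer because the two acetyl groups of A5 are equivalent. On economy of the stereo-defining step it is the better plan, since the chosen route spends a stoichiometric (recoverable) auxiliary and a cryogenic metalation.
- Against it: the level and sense of selection by an esterase for a malonate bearing methyl and a ten-carbon lipophilic chain cannot be predicted. The closure needs the least acidic position of A5, reached only as a dianion with excess strong base, to attack a neopentyl-type ester, and triacylmethanes tend to lose an acyl group under such conditions. In the chosen plan the nucleophile is the carbon between two ketones of 17, formed with an alkoxide.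
- Comparison: ring B would take four steps against three, which is practically equal. The alternative does not touch ring A, so it complements the chosen key step more than it competes with it; A6 could replace the product of steps 6 to 8 without further change.

Alternative 3: The cut is in ring B between B1 and B6. The achiral, symmetric bis(β-keto ester) A7 would be closed by a chiral magnesium Lewis acid and an amine base, so that the α-carbon of one arm attacks the ester of the other and gives A8.

- In its favour: A7 is easy to assemble, the stereocentre is created in the ring-forming step from an achiral substrate, and the ester left on B1 acts as a blocking group, so the acetyl group can afterwards only go to B5. On ease of precursor synthesis this alternative is the better one.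
- Against it: selection between enantiotopic ester arms in a Dieckmann closure under soft enolisation has no close precedent. The product is a strongly chelating acid that would hold the magnesium and stop turnover, and the closure is reversible, which can erode selectivity. After the key step, C-acetylation at B5 and removal of the ester from B1 are still needed; losing the ester before acetylation would give an achiral trione and erase the stereochemical information.
- Comparison: it is as speculative as the chosen key step, so on mechanistic risk the two are equal. The difference is where the risk sits: on the stereocentre here (failure costs enantiopurity), on ring A in the chosen plan (failure costs yield). Ring B would take about six steps against three.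

Key step: step 4

Remarks on the chemistry (assumptions):
- The enolised triones are drawn in one tautomeric form, and the descriptors quoted refer to the form drawn.
- The sense of induction in step 7 is taken to follow the chelate model given there; if correlation shows the opposite sense, the D-enantiomer of 11 is used and nothing else changes.

## Route

Step 1
Reactants: 1 ethyl 5-oxohexanoate
Product: 2 6,6-dimethyltetrahydro-2H-pyran-2-one
Conditions: MeMgBr (1.05 equiv), THF, −78 → 0 °C; then 1 M HCl, 25 °C
Reagents that add atoms: methylmagnesium bromide, C[Mg]Br
Why: Grignard addition is faster at the ketone than at the ester at low temperature, and the tertiary alkoxide or hydroxy ester closes to the six-membered lactone on warming and acid work-up (chemoselective Grignard addition, then lactonisation).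

Step 2
Reactants: 3 heptan-2-one; 2 6,6-dimethyltetrahydro-2H-pyran-2-one
Product: 4 2-hydroxy-2-methyltridecane-6,8-dione
Conditions: 3 (1.3 equiv), LiN(iPr)2 (1.3 equiv), THF, −78 °C; then 2, −78 → 0 °C; aq. NH4Cl
Reagents that add atoms: none
Why: Crossed Claisen condensation: the kinetic methyl enolate of 3 adds to the lactone carbonyl, the lithium hemiketal alkoxide survives at low temperature, and after ring opening the tertiary alkoxide deprotonates the new β-diketone, which prevents a second addition.

Step 3
Reactants: 4 2-hydroxy-2-methyltridecane-6,8-dione
Product: 5 (1E)-1-(6,6-dimethyltetrahydro-2H-pyran-2-ylidene)heptan-2-one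
Conditions: p-TolSO3H·H2O (5 mol %), PhMe, 4 Å molecular sieves, 50 °C
Reagents that add atoms: none
Why: Acid-catalysed cyclodehydration: the tertiary hydroxyl forms the six-membered hemiketal with the nearer ketone, and loss of water towards the doubly activated methylene gives the conjugated exocyclic β-alkoxy enone; an E/Z mixture is acceptable.

Step 4
Reactants: 5 (1E)-1-(6,6-dimethyltetrahydro-2H-pyran-2-ylidene)heptan-2-one; 6 malonyl dichloride
Product: 8 1-(5,7-dihydroxy-2,2-dimethylchroman-8-yl)hexan-1-one, via keto acyl chloride 7 (not isolated)
Conditions: 6 (1.0 equiv, slow addition), CH2Cl2, −40 → 20 °C, N2 sweep, no base; then MeOH, aq. NaHCO3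
Reagents that add atoms: none
Why: Proposed new method: the push–pull α-carbon of 5 should be C-acylated by one acid chloride group of 6 to give 7 (bond C8–C7), and an acid-catalysed proton shift from the pyran methylene to a carbonyl oxygen then gives the tautomer of 7 with an endocyclic enol ether and a hydrogen-bonded enolised 1,3-diketone, whose ring carbon attacks the second acid chloride group (bond C5–C4a). Loss of HCl and two enolisations then give the phloroglucinol ring, aromatisation making the closure irreversible. The closest known reaction type is the Effenberger condensation of alkyl enol ethers of ketones with malonyl dichloride at both α-carbons to give cyclohexane-1,3,5-triones, here applied across the enol-ether carbon C8a of a β-alkoxy enone. Ring A closes by a 6-(enol-endo)-exo-trig acylation and no stereocentre is formed. Three six-membered closures compete for the second acid chloride: on the pyran carbon (wanted), on the hexanoyl oxygen (giving a 4-hydroxy-2-pyranone) and on the α-methylene of the pentyl chain (giving an isomeric butyl-substituted phloroglucinol). The wanted one should be favoured because the enol-ether oxygen is alkylated and cannot close as it does in silyl enol ethers, because only the tautomer leading to it keeps a chelated enolised diketone, and because base is left out, so that no acylketene (which is trapped on oxygen) forms and acylation of the hexanoyl oxygen stays a cationic event that chloride can reverse. Hexanoyl then stands next to the pyran-oxygen carbon by construction, and either geometric isomer of 5 serves because the double bond of 7 rotates easily.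

Step 5
Reactants: 8 1-(5,7-dihydroxy-2,2-dimethylchroman-8-yl)hexan-1-one
Product: 9 1-(5,7-dihydroxy-2,2-dimethyl-2H-chromen-8-yl)hexan-1-one
Conditions: DDQ (1.1 equiv), 1,4-dioxane, 80 °C
Reagents that add atoms: none
Why: Quinone dehydrogenation of a 2,2-dimethylchroman: hydride is taken from the benzylic C4, whose cation is stabilised by the ortho and para oxygens, and loss of the C3 proton gives the chromene; the acyl-deactivated, chelated phenol ring should tolerate the oxidant.

Step 6
Reactants: 10 ethyl 2-methyl-3-oxobutanoate; 11 L-valine tert-butyl ester
Product: 12 ethyl (2Z)-3-{[(2S)-1-tert-butoxy-3-methyl-1-oxobutan-2-yl]amino}-2-methylbut-2-enoate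
Conditions: BF3·OEt2 (2 mol %), cyclohexane, reflux, Dean–Stark
Reagents that add atoms: none
Why: Condensation of a β-keto ester with a primary amine gives the enamino ester, held in the Z form by the N–H···O=C hydrogen bond; the labile stereocentre of 10 disappears.

Step 7
Reactants: 12 ethyl (2Z)-3-{[(2S)-1-tert-butoxy-3-methyl-1-oxobutan-2-yl]amino}-2-methylbut-2-enoate; 13 geranyl bromide
Product: 15 ethyl (2R,4E)-2-acetyl-2,5,9-trimethyldeca-4,8-dienoate, via alkylated imine 14 (not isolated)
Conditions: LiN(iPr)2 (1.1 equiv), THF, −78 °C; 13 (1.2 equiv), −78 → −40 °C; then 10% aq. citric acid, 25 °C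
Reagents that add atoms: water, O
Why: Asymmetric alkylation of the lithium aza-enolate of a chiral enamino ester (the established way to α,α-dialkyl β-keto esters): lithium is chelated by nitrogen and both ester carbonyls, the isopropyl group of the valine unit screens one face, and geranyl bromide enters SN2 at its primary carbon on the open face to set the quaternary centre as R. Mild aqueous acid then hydrolyses the imine and returns the auxiliary without touching the tert-butyl ester or the alkenes.

Step 8
Reactants: 15 ethyl (2R,4E)-2-acetyl-2,5,9-trimethyldeca-4,8-dienoate; 16 diketene
Product: 18 (4R)-2-acetyl-4-[(2E)-3,7-dimethylocta-2,6-dien-1-yl]-4-methylcyclohexane-1,3,5-trione, via trioxo ester 17 (not isolated)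
Conditions: LiN(iPr)2 (1.05 equiv), THF, −78 °C; enolate added to 16 (1.3 equiv), THF, −78 °C; then KOtBu (3 equiv), −78 → 25 °C; 1 M HCl
Reagents that add atoms: none
Why: Only the acetyl methyl of 15 can be deprotonated, and its enolate opens diketene at the acyl carbon to give the 3,5,7-trioxo ester 17 (bond B1–B6). With excess hindered alkoxide the carbon between the two outer ketones attacks the ester in a Claisen (Dieckmann-type) 6-exo-trig closure (bond B4–B5), the mode known from cyclisations of 3,5,7-trioxo esters to acylphloroglucinols. The quaternary centre cannot enolise and is carried through, and the usual aldol mode is blocked because the ester α-carbon is quaternary.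

Step 9
Reactants: 18 (4R)-2-acetyl-4-[(2E)-3,7-dimethylocta-2,6-dien-1-yl]-4-methylcyclohexane-1,3,5-trione; 9 1-(5,7-dihydroxy-2,2-dimethyl-2H-chromen-8-yl)hexan-1-one
Product: 21 1-[6-({(3R)-5-acetyl-3-[(2E)-3,7-dimethylocta-2,6-dien-1-yl]-2,4-dihydroxy-3-methyl-6-oxocyclohexa-1,4-dien-1-yl}methyl)-5,7-dihydroxy-2,2-dimethyl-2H-chromen-8-yl]hexan-1-one, via Mannich base 19 (not isolated), via methylidene trione 20 (not isolated)
Conditions: 18, [Me2N=CH2]I (1.0 equiv), iPr2NEt (1.0 equiv), CH2Cl2, 0 °C; then 9 (1.0 equiv), MeCN, 50 °C
Reagents that add atoms: N,N-dimethylmethyleneiminium iodide, C=[N+](C)C.[I-]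
Why: Mannich reaction at B1, the only free and most acidic carbon of 18, gives 19. On warming, β-elimination of dimethylamine gives the alkylidene trione 20, which is captured by C6 of 9, its only unsubstituted ring carbon, activated by two ortho hydroxyls (Friedel–Crafts-type Michael addition). Fixing the one-carbon unit on one partner before the other is added is what favours the cross-product, and the stereocentre is not involved.

## Compound list

1 | ethyl 5-oxohexanoate | CCOC(=O)CCCC(C)=O | starting material
2 | 6,6-dimethyltetrahydro-2H-pyran-2-one | CC1(C)CCCC(=O)O1 | intermediate
3 | heptan-2-one | CCCCCC(C)=O | starting material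
4 | 2-hydroxy-2-methyltridecane-6,8-dione (open form; equilibrates with its cyclic hemiketal and enols) | CCCCCC(=O)CC(=O)CCCC(C)(C)O | intermediate
5 | (1E)-1-(6,6-dimethyltetrahydro-2H-pyran-2-ylidene)heptan-2-one | CCCCCC(=O)/C=C1\CCCC(C)(C)O1 | intermediate
6 | malonyl dichloride (propanedioyl dichloride) | O=C(Cl)CC(Cl)=O | starting material
7 | 4-(6,6-dimethyltetrahydro-2H-pyran-2-ylidene)-3,5-dioxodecanoyl chloride | CCCCCC(=O)C(C(=O)CC(=O)Cl)=C1CCCC(C)(C)O1 | intermediate (not isolated)
8 | 1-(5,7-dihydroxy-2,2-dimethylchroman-8-yl)hexan-1-one | CCCCCC(=O)c1c(O)cc(O)c2c1OC(C)(C)CC2 | intermediate
9 | 1-(5,7-dihydroxy-2,2-dimethyl-2H-chromen-8-yl)hexan-1-one | CCCCCC(=O)c1c(O)cc(O)c2c1OC(C)(C)C=C2 | intermediate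
10 | ethyl 2-methyl-3-oxobutanoate (racemic) | CCOC(=O)C(C)C(C)=O | starting material
11 | L-valine tert-butyl ester, tert-butyl (2S)-2-amino-3-methylbutanoate | CC(C)[C@H](N)C(=O)OC(C)(C)C | starting material
12 | ethyl (2Z)-3-{[(2S)-1-tert-butoxy-3-methyl-1-oxobutan-2-yl]amino}-2-methylbut-2-enoate | CCOC(=O)/C(C)=C(C)\N[C@@H](C(C)C)C(=O)OC(C)(C)C | intermediate
13 | geranyl bromide, (2E)-1-bromo-3,7-dimethylocta-2,6-diene | CC(C)=CCC/C(C)=C/CBr | starting material
14 | ethyl (2R,4E)-2-(1-{[(2S)-1-tert-butoxy-3-methyl-1-oxobutan-2-yl]imino}ethyl)-2,5,9-trimethyldeca-4,8-dienoate | CCOC(=O)[C@](C)(C/C=C(\C)CCC=C(C)C)C(C)=N[C@@H](C(C)C)C(=O)OC(C)(C)C | intermediate (not isolated)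
15 | ethyl (2R,4E)-2-acetyl-2,5,9-trimethyldeca-4,8-dienoate | CC(=O)[C@@](C)(C/C=C(\C)CCC=C(C)C)C(=O)OCC | intermediate
16 | diketene, 4-methylideneoxetan-2-one | C=C1CC(=O)O1 | starting material
17 | ethyl (2R,4E)-2-(3,5-dioxohexanoyl)-2,5,9-trimethyldeca-4,8-dienoate | CC(=O)CC(=O)CC(=O)[C@@](C)(C/C=C(\C)CCC=C(C)C)C(=O)OCC | intermediate (not isolated)
18 | (4R)-2-acetyl-4-[(2E)-3,7-dimethylocta-2,6-dien-1-yl]-4-methylcyclohexane-1,3,5-trione, drawn as the 3,5-dihydroxy-2,5-dienone tautomer | C1=C(O)[C@@](C)(C/C=C(\C)CCC=C(C)C)C(O)=C(C(C)=O)C1=O | intermediate
19 | 2-acetyl-6-[(dimethylamino)methyl]-4-[(2E)-3,7-dimethylocta-2,6-dien-1-yl]-4-methylcyclohexane-1,3,5-trione, quaternary carbon as in 18 (R in the enol form drawn) | CN(C)CC1=C(O)[C@@](C)(C/C=C(\C)CCC=C(C)C)C(O)=C(C(C)=O)C1=O | intermediate (not isolated)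
20 | 2-acetyl-4-[(2E)-3,7-dimethylocta-2,6-dien-1-yl]-4-methyl-6-methylidenecyclohexane-1,3,5-trione, same spatial arrangement at the quaternary carbon as in 18 | C=C1C(=O)[C@@](C)(C/C=C(\C)CCC=C(C)C)C(O)=C(C(C)=O)C1=O | intermediate (not isolated)
21 | 1-[6-({(3R)-5-acetyl-3-[(2E)-3,7-dimethylocta-2,6-dien-1-yl]-2,4-dihydroxy-3-methyl-6-oxocyclohexa-1,4-dien-1-yl}methyl)-5,7-dihydroxy-2,2-dimethyl-2H-chromen-8-yl]hexan-1-one (CNP0319887.1) | CCCCCC(=O)c1c(O)c(CC2=C(O)[C@@](C)(C/C=C(\C)CCC=C(C)C)C(O)=C(C(C)=O)C2=O)c(O)c2c1OC(C)(C)C=C2 | target

## Step count and least certain steps

Total step count: 9. Longest linear sequence: 6 steps (1, 2, 3, 4, 5, 9). The ring B branch has 4 steps (6, 7, 8, 9).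

**Step 4 (key step, new method).** The most likely failure is ring closure of 7 through the hexanoyl oxygen (lactonisation to a pyranone) or through the α-methylene of the pentyl chain instead of the pyran carbon, because all three form six-membered rings and only the tautomer argument separates them. Further risks are acylation of the phenols of 8 by unreacted 6 and acid-induced opening of the tertiary pyran ether by the HCl formed. A basic second stage of the kind used in related annulations could be tried to return O-acylated material to the carbon pathway, but that only changes conditions.

The fallback uses known chemistry and gives up the ring A line (compounds 1 to 8). It sets out from none of the numbered compounds but from commercial benzene-1,3,5-triol. Friedel–Crafts acylation with hexanoyl chloride (AlCl3, PhNO2/CH2Cl2) gives 1-(2,4,6-trihydroxyphenyl)hexan-1-one F1. Condensation of F1 with 3-methylbut-2-enal (ethylenediammonium diacetate cat., PhMe, 110 °C; Knoevenagel condensation, then oxa-6π electrocyclisation) gives 9 directly, together with the isomer closed on the other oxygen, 1-(5,7-dihydroxy-2,2-dimethyl-2H-chromen-6-yl)hexan-1-one F2, which must be separated. The route is rejoined at 9. The orientation control of the key step is lost, which is the reason this is only the fallback.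

**Step 9.** The most likely failure is loss of cross-selectivity. Retro-Mannich cleavage of 19, or transfer of the aminomethyl group to 9, lets 20 meet free 18 and gives symmetrical methylene-bis compounds. Prolonged heating could also cause dehydrative ring closure between a phenol and a trione carbonyl.

The fallback reverses the roles and sets out from 9. Aminomethylation at C6 ([Me2N=CH2]I, CH2Cl2, 0 °C) gives 1-{6-[(dimethylamino)methyl]-5,7-dihydroxy-2,2-dimethyl-2H-chromen-8-yl}hexan-1-one F3, which is isolated and purified. Heating F3 with 18 (1,4-dioxane, 90 °C) generates the ortho-quinone methide of ring A by loss of dimethylamine, and the enol of 18 adds at B1. The route is rejoined at 21.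

**Step 8.** The most likely failure is incomplete acetoacetylation, because the acidic product protonates unreacted enolate. Other risks are acylation of the enolate on oxygen by diketene, and base-induced cleavage next to the quaternary carbon during the closure.

The fallback builds the chain stepwise and sets out from 15. The methyl enolate (LiN(iPr)2, THF, −78 °C) is acetylated with N-methoxy-N-methylacetamide to give ethyl (2R,4E)-2,5,9-trimethyl-2-(3-oxobutanoyl)deca-4,8-dienoate F4. Its dianion (LiN(iPr)2, 2.2 equiv), which can only form at the terminal methyl, is acetylated with the same amide to give 17, now isolated. Closure with KOtBu as in step 8 rejoins the route at 18.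

**Step 7.** The most likely failure is insufficient or reversed facial selectivity, because the acyclic aza-enolate is less rigid than its cyclic counterparts and the sense depends on the donor environment of lithium. Attack at the tertiary end of the allylic bromide is a minor risk.

The fallback gives up asymmetric bond formation and sets out from 10 and 13. Alkylation of the sodium enolate (NaH, THF, 0 → 25 °C) gives racemic ethyl (4E)-2-acetyl-2,5,9-trimethyldeca-4,8-dienoate F5. The enantiomers are separated by preparative chromatography on a chiral stationary phase, and the R enantiomer rejoins the route at 15. The absolute configuration would be assigned by correlation with material from step 7 or by chiroptical comparison at the stage of 18.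

**Step 5.** The most likely failure is oxidative degradation of the electron-rich dihydroxyaryl ketone, or addition of the C6 position to the quinone, in competition with benzylic hydride abstraction.

The fallback changes to a protected, non-quinone sequence and sets out from 8. Acetylation (Ac2O, pyridine) gives 8-hexanoyl-2,2-dimethylchroman-5,7-diyl diacetate F6. Radical benzylic bromination (N-bromosuccinimide, azobisisobutyronitrile cat., PhCF3, 80 °C) gives 4-bromo-8-hexanoyl-2,2-dimethylchroman-5,7-diyl diacetate F7. Elimination with 1,8-diazabicyclo[5.4.0]undec-7-ene gives 8-hexanoyl-2,2-dimethyl-2H-chromene-5,7-diyl diacetate F8. Methanolysis (K2CO3 cat., MeOH, 0 °C) rejoins the route at 9.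

## Further compounds

F1 | step 4 | 1-(2,4,6-trihydroxyphenyl)hexan-1-one | CCCCCC(=O)c1c(O)cc(O)cc1O
F2 | step 4 | 1-(5,7-dihydroxy-2,2-dimethyl-2H-chromen-6-yl)hexan-1-one | CCCCCC(=O)c1c(O)cc2OC(C)(C)C=Cc2c1O
F3 | step 9 | 1-{6-[(dimethylamino)methyl]-5,7-dihydroxy-2,2-dimethyl-2H-chromen-8-yl}hexan-1-one | CCCCCC(=O)c1c(O)c(CN(C)C)c(O)c2c1OC(C)(C)C=C2
F4 | step 8 | ethyl (2R,4E)-2,5,9-trimethyl-2-(3-oxobutanoyl)deca-4,8-dienoate | CC(=O)CC(=O)[C@@](C)(C/C=C(\C)CCC=C(C)C)C(=O)OCC
F5 | step 7 | ethyl (4E)-2-acetyl-2,5,9-trimethyldeca-4,8-dienoate (racemic) | CC(=O)C(C)(C/C=C(\C)CCC=C(C)C)C(=O)OCC
F6 | step 5 | 8-hexanoyl-2,2-dimethylchroman-5,7-diyl diacetate | CCCCCC(=O)c1c(OC(C)=O)cc(OC(C)=O)c2c1OC(C)(C)CC2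
F7 | step 5 | 4-bromo-8-hexanoyl-2,2-dimethylchroman-5,7-diyl diacetate (racemic) | CCCCCC(=O)c1c(OC(C)=O)cc(OC(C)=O)c2c1OC(C)(C)CC2Br
F8 | step 5 | 8-hexanoyl-2,2-dimethyl-2H-chromene-5,7-diyl diacetate | CCCCCC(=O)c1c(OC(C)=O)cc(OC(C)=O)c2c1OC(C)(C)C=C2
A1 | alternative 1 | 3-ethoxycyclobut-2-en-1-one | CCOC1=CC(=O)C1
A2 | alternative 1 | triisopropyl[(5-methylhex-4-en-1-yn-1-yl)oxy]silane | CC(C)=CCC#CO[Si](C(C)C)(C(C)C)C(C)C
A3 | alternative 1 | 5-ethoxy-2-(3-methylbut-2-en-1-yl)-3-[(triisopropylsilyl)oxy]phenol | CC(C)=CCc1c(O)cc(OCC)cc1O[Si](C(C)C)(C(C)C)C(C)C
A4 | alternative 2 | dimethyl 2-[(2E)-3,7-dimethylocta-2,6-dien-1-yl]-2-methylpropanedioate | COC(=O)C(C)(C/C=C(\C)CCC=C(C)C)C(=O)OC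
A5 | alternative 2 | methyl (2S,4E)-2-(2-acetyl-3-oxobutanoyl)-2,5,9-trimethyldeca-4,8-dienoate | COC(=O)[C@@](C)(C/C=C(\C)CCC=C(C)C)C(=O)C(C(C)=O)C(C)=O
A6 | alternative 2 | (4R)-2-acetyl-4-[(2E)-3,7-dimethylocta-2,6-dien-1-yl]-4-methylcyclohexane-1,3,5-trione, enol form (identical with 18) | C1=C(O)[C@@](C)(C/C=C(\C)CCC=C(C)C)C(O)=C(C(C)=O)C1=O
A7 | alternative 3 | dimethyl 4-[(2E)-3,7-dimethylocta-2,6-dien-1-yl]-4-methyl-3,5-dioxoheptanedioate | COC(=O)CC(=O)C(C)(C/C=C(\C)CCC=C(C)C)C(=O)CC(=O)OC
A8 | alternative 3 | methyl 3-[(2E)-3,7-dimethylocta-2,6-dien-1-yl]-3-methyl-2,4,6-trioxocyclohexane-1-carboxylate, enol form, single enantiomer as drawn | COC(=O)C1=C(O)[C@@](C)(C/C=C(\C)CCC=C(C)C)C(O)=CC1=O
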